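The vessel is closed, stirred and held at one temperature; first end groups and second end groups join to links, and links then disappear.

| flask | first end groups | second end groups | remark | time |
|---|---|---|---|---|
| winter | 20 mM | 13 mM | run made earlier |  |
| spring | 20 mM | 130 mM | run made earlier |  |
| elm | 20 mM | 20.0 mM |  | 1.0 h |
| birch | 20 mM | 40.0 mM |  | 1.0 h |
| cedar | 20 mM | 80.0 mM |  | 1.0 h |
| oak | 20 mM | 150 mM |  | 1.0 h |

| run | time / min | links / % | first end groups / % |
|---|---|---|---|
| winter | 5.00 | 10.0 | 89.4 |
| winter | 8.00 | 13.4 | 83.6 |
| winter | 12.0 | 16.8 | 77.5 |
| winter | 20.0 | 19.6 | 68.6 |
| winter | 40.0 | 18.4 | 55.5 |
| winter | 60.0 | 14.9 | 48.6 |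
| spring | 10.0 | 66.5 | 9.2 |
| spring | 20.0 | 51.3 | 0.4 |
| spring | 30.0 | 38.3 | 0.4 |
| spring | 40.0 | 29.2 | 0.4 |
| spring | 50.0 | 23.3 | 0 |
| spring | 60.0 | 19.2 | 0.1 |

(scatter of a reading: 0.3 percentage points)

- "hardly changes" means that all values lie within two and a half points (for a concentration: within two and a half percent of the largest)

- amount of links at the end, in percent of the first end groups charged for elm, birch, cedar, oak, in this order
- how the row runs (hardly changes / falls all the way / rises all the way / rises, then falls / falls, then rises)

How fast do the end groups join? Take the spring run: first end groups fall to 9.2% in 10.0 min, while c(second end groups) stays near 120 mM. That gives a joining constant of 0.00199 /mM/min.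

How fast do links go? In the spring run first end groups read 0.4% at 20.0 min, so from there links fall unfed, from 51.3% to 29.2% by 40.0 min. That is a loss constant of 0.0282 /min.

Where does control change hands? Late in a flask with excess second end groups, first end groups die away in a pseudo-first-order tail, with constant kf times the excess c(second end groups) minus c(first end groups). I reckon this for the charge of first end groups and the late time of the asked flasks: while that tail is slower than the loss of links, links follow their feed, and more second end groups should leave more links at the end. Once it is faster, links made early have longer to fall, and more second end groups should leave fewer. The two constants are equal at the crossing charge, c(first end groups) plus the loss constant over the joining constant: 34.2 mM.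

But the loss slows in the spring run: from 40.0 min to 60.0 min it reads 0.0210 /min. Doesn't that move the crossing? It does, to 30.5 mM, which still lies above elm's charge and below birch's.

So what do I commit to? I expect the row to rise from elm to birch, then fall. For oak the tail constant is 0.258 /min, well above the loss constant, so oak should end close to the 19.2% that the spring run reads at the same time.

The forecast gave 21%, 24.5%, 20.7% and 18.8%, shape rises, then falls, on the grounds that “low excess gives slow formation and incomplete conversion, while high excess gives early formation and more time for decay”.

The flasks give 20.7%, 24.3%, 20.6% and 18.9%: rises, then falls.

    links → over-reaction product (k = 0.0280 /min)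
    first end groups + second end groups → links (k = 2.00 /M/min)
    links ⇌ isomer of the product (K = 0.510, k = 0.0200 /min)

The row turns at 35 mM, close to the crossing charge of 34.2 mM. In elm, below the crossing, links are made, each step taken net, 1.56 times as fast as they are used up at 0.227 h and 0.621 times as fast at 1.00 h, with 29% of the first end groups still there. Oak, charged at 4.39 times the crossing, has 0% of its first end groups left at the end, and there the local order of links in second end groups is −0.080.

The data are calculated on assumed constants, and the scatter is random.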